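## Retrosynthetic overview

1. Target ⇒ meso bis[(Z)-bromoalkene] bis(β-keto aldehyde): one twofold intramolecular Ni/Cr alkenyl–aldehyde addition closes rings A and B together, and a chiral chromium ligand makes both carbinols (R), which desymmetrizes the meso precursor.
2. Meso precursor ⇒ tetraol (fourfold oxidation) ⇒ 1,1,6,6-tetrabromohexa-1,5-diene plus two diol arms of opposite quaternary configuration, joined by two successive trans-selective B-alkyl Suzuki couplings that fix both (Z)-bromoalkenes.
3. Both diol arms ⇒ one racemic α-allyl-α-methyl β-keto ester, split by a catalyst-controlled ketone reduction (temporary carbinol) and ester reduction; both diastereomers are used.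
4. Keto ester ⇒ ethyl 2-methylpent-4-enoate + 4-methylpent-3-enoic acid; tetrabromide ⇒ 2,5-dimethoxytetrahydrofuran.
5. Ring order: no ring exists before the last step; rings A and B form there in the same operation.

Reading of the target (C30H46O4): ring A has quaternary C (R) and carbinol (R); ring B has quaternary C (S) and carbinol (R); both exocyclic alkenes are Z (linker CH2 cis to the carbinol carbon). The quaternary centres are therefore opposite and the carbinols alike, so a precursor that is meso at the quaternary centres plus reagent control at the carbinols gives exactly this isomer.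

The ligand L = N-[2-(4-isopropyl-4,5-dihydro-1,3-oxazol-2-yl)-6-methoxyphenyl]methanesulfonamide is used as whichever enantiomer delivers the alkenyl group to the Re face of the aldehyde; a pilot run settles the choice.

## Route

Step 1
Reactants: 1 ethyl 2-methylpent-4-enoate (racemic); 2 4-methylpent-3-enoic acid
Product: 5 ethyl 2,6-dimethyl-3-oxo-2-(prop-2-en-1-yl)hept-5-enoate (racemic), via 4-methylpent-3-enoyl chloride 3 (not isolated), via lithium ester enolate 4 (not isolated)
Conditions: 2, (COCl)2, DMF (cat.), CH2Cl2, 0 → 23 °C, evaporate; 1, LiN(iPr)2, THF, −78 °C; enolate 4 cannulated into 3 (1.3 equiv), THF, −78 °C; aq. NH4Cl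
Reagents that add atoms: none
Why: Crossed Claisen-type C-acylation of a fully substituted lithium ester enolate by an acid chloride, run by inverse addition so that the acidic CH2 next to the new ketone never meets free enolate and the alkene stays out of conjugation; the quaternary carbon is made racemic on purpose, because the target holds it once as (R) and once as (S).

Step 2
Reactants: 5 ethyl 2,6-dimethyl-3-oxo-2-(prop-2-en-1-yl)hept-5-enoate (racemic)
Product: 6 ethyl (2S,3S)-3-hydroxy-2,6-dimethyl-2-(prop-2-en-1-yl)hept-5-enoate; 7 ethyl (2R,3S)-3-hydroxy-2,6-dimethyl-2-(prop-2-en-1-yl)hept-5-enoate (1:1, taken on together)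
Conditions: (R)-Me-CBS [(R)-1-methyl-3,3-diphenyltetrahydro-1H,3H-pyrrolo[1,2-c][1,3,2]oxazaborole] (20 mol %), catecholborane (2 equiv), toluene, −40 → −20 °C; MeOH, aq. NaOH wash
Reagents that add atoms: none
Why: Corey–Bakshi–Shibata reduction in which the catalyst reads the quaternary carbon as the large and the CH2 as the small ketone substituent and so sets (3S) in both enantiomers of 5 (the sense in which this catalyst gives (S)-1-phenylethanol), which turns the racemate into two diastereomers that each carry one quaternary configuration, while catecholborane leaves the ester and the alkenes alone at this temperature.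

Step 3
Reactants: 6 ethyl (2S,3S)-3-hydroxy-2,6-dimethyl-2-(prop-2-en-1-yl)hept-5-enoate; 7 ethyl (2R,3S)-3-hydroxy-2,6-dimethyl-2-(prop-2-en-1-yl)hept-5-enoate (as the mixture)
Product: 8 (2R,3S)-2,6-dimethyl-2-(prop-2-en-1-yl)hept-5-ene-1,3-diol; 9 (2S,3S)-2,6-dimethyl-2-(prop-2-en-1-yl)hept-5-ene-1,3-diol (separated on silica gel)
Conditions: LiAlH4, THF, 0 °C; H2O, aq. NaOH; chromatography
Reagents that add atoms: none
Why: LiAlH4 reduction of the ester to the primary alcohol touches no stereocentre (the C2 label switches only because CH2OH now ranks below C3), and the two 1,3-diols, being diastereomers, are separated, which resolves the quaternary centre with both halves kept (8 becomes ring A, 9 becomes ring B).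

Step 4
Reactants: 10 2,5-dimethoxytetrahydrofuran (cis/trans mixture)
Product: 12 1,1,6,6-tetrabromohexa-1,5-diene, via succinaldehyde 11 (not isolated)
Conditions: H2O, 90 °C, MeOH distilled off; extract into CH2Cl2; CBr4 (4.4 equiv), PPh3 (8.8 equiv), CH2Cl2, 0 °C
Reagents that add atoms: carbon tetrabromide, BrC(Br)(Br)Br
Why: Acetal hydrolysis followed by twofold Ramirez dibromo-olefination (first stage of the Corey–Fuchs sequence) of the dialdehyde; no stereocentre is formed.

Step 5
Reactants: 8 (2R,3S)-2,6-dimethyl-2-(prop-2-en-1-yl)hept-5-ene-1,3-diol; 12 1,1,6,6-tetrabromohexa-1,5-diene (3 equiv, excess recovered)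
Product: 14 (2R,3S)-2-[(4Z)-4,9,9-tribromonona-4,8-dien-1-yl]-2,6-dimethylhept-5-ene-1,3-diol, via triboryl intermediate 13 (not isolated)
Conditions: 8, 9-BBN (3.3 equiv), THF, 0 → 23 °C; then 3 M aq. K3PO4, 12, PdCl2(dppf) (5 mol %; dppf = 1,1'-bis(diphenylphosphino)ferrocene), AsPh3 (5 mol %), DMF, 23 °C
Reagents that add atoms: none
Why: 9-BBN hydroborates only the monosubstituted alkene (the hydroxyls are masked in the flask as borinates, the trisubstituted alkene is too hindered), and the trans-selective mono B-alkyl Suzuki–Miyaura coupling of a 1,1-dibromoalkene replaces the bromine trans to the chain, so the bromine left behind is cis to the chain, i.e. the (Z)-bromoalkene, while the excess of 12 keeps the second dibromoalkene unreacted.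

Step 6
Reactants: 9 (2S,3S)-2,6-dimethyl-2-(prop-2-en-1-yl)hept-5-ene-1,3-diol; 14 (2R,3S)-2-[(4Z)-4,9,9-tribromonona-4,8-dien-1-yl]-2,6-dimethylhept-5-ene-1,3-diol
Product: 16 (5S,6R,10Z,14Z,19S,20S)-10,15-dibromo-6,19-bis(hydroxymethyl)-2,6,19,23-tetramethyltetracosa-2,10,14,22-tetraene-5,20-diol, via triboryl intermediate 15 (not isolated)
Conditions: 9 (1.5 equiv), 9-BBN (5 equiv), THF, 0 → 23 °C; then 3 M aq. K3PO4, 14, PdCl2(dppf) (5 mol %), AsPh3 (5 mol %), DMF, 23 °C
Reagents that add atoms: none
Why: The same hydroboration and trans-selective B-alkyl Suzuki–Miyaura coupling at the remaining 1,1-dibromoalkene (the trisubstituted (Z)-bromoalkene already present is inert at 23 °C) attaches the arm of opposite quaternary configuration and sets the second (Z)-bromoalkene; because the linker is symmetric, it does not matter which diol was attached first.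

Step 7
Reactants: 16 (5S,6R,10Z,14Z,19S,20S)-10,15-dibromo-6,19-bis(hydroxymethyl)-2,6,19,23-tetramethyltetracosa-2,10,14,22-tetraene-5,20-diol
Product: 17 (2R,6Z,10Z,15S)-6,11-dibromo-2,15-dimethyl-2,15-bis(4-methylpent-3-enoyl)hexadeca-6,10-dienedial (meso)
Conditions: Dess–Martin periodinane (8 equiv), NaHCO3, CH2Cl2, 0 → 23 °C; filter through silica, use at once
Reagents that add atoms: none
Why: Dess–Martin oxidation of the two primary and two secondary hydroxyls under buffered, non-basic conditions, which keeps the β,γ-unsaturated ketones out of conjugation, cannot epimerize the non-enolizable quaternary carbons, and erases the two temporary (S)-carbinols so that 17 is a meso compound.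

Step 8
Reactants: 17 (2R,6Z,10Z,15S)-6,11-dibromo-2,15-dimethyl-2,15-bis(4-methylpent-3-enoyl)hexadeca-6,10-dienedial
Product: 18 CNP0297042.3, 1-[(1R,2R,3Z)-2-hydroxy-3-{4-[(1Z,2R,3S)-2-hydroxy-3-methyl-3-(4-methylpent-3-enoyl)cyclohexylidene]butylidene}-1-methylcyclohexyl]-4-methylpent-3-en-1-one
Conditions: CrCl2 (10 equiv), ligand L (11 equiv, enantiomer giving the (R)-carbinols), Et3N (11 equiv), THF, 23 °C; NiCl2(dmp) (2 mol %; dmp = 2,9-dimethyl-1,10-phenanthroline); 17 added over 12 h (2 mM final), 23 °C; aq. work-up
Reagents that add atoms: none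
Why: Proposed new method: a twofold intramolecular Nozaki–Hiyama–Kishi reaction in which each (Z)-alkenyl bromide is activated by nickel, passed with retention of geometry to trivalent chromium, and added 6-exo to its own neopentyl aldehyde (ketones are inert to alkenylchromium), while the chromium-bound sulfonamide ligand directs attack to the Re face of both enantiotopic aldehydes of meso 17 and so gives the (R)-carbinol in ring A (matched or mismatched with the (R)-quaternary carbon) and in ring B (the opposite case with the (S)-quaternary carbon); the closest known chemistry is the ligand-controlled asymmetric Ni/Cr alkenylation of aldehydes and the intramolecular Nozaki–Hiyama–Kishi closure of 2-alkylidenecyclohexanols, but their combination as a desymmetrizing double cyclization is untested.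

## Compound list

1 | ethyl 2-methylpent-4-enoate (racemic) | CCOC(=O)C(C)CC=C | starting material
2 | 4-methylpent-3-enoic acid | CC(C)=CCC(=O)O | starting material
3 | 4-methylpent-3-enoyl chloride | CC(C)=CCC(=O)Cl | intermediate
4 | lithium enolate of 1, lithium 1-ethoxy-2-methylpenta-1,4-dien-1-olate (E/Z mixture) | CCOC(O[Li])=C(C)CC=C | intermediate
5 | ethyl 2,6-dimethyl-3-oxo-2-(prop-2-en-1-yl)hept-5-enoate (racemic) | CCOC(=O)C(C)(CC=C)C(=O)CC=C(C)C | intermediate
6 | ethyl (2S,3S)-3-hydroxy-2,6-dimethyl-2-(prop-2-en-1-yl)hept-5-enoate | CC(C)=CC[C@H](O)[C@](C(=O)OCC)(C)CC=C | intermediate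
7 | ethyl (2R,3S)-3-hydroxy-2,6-dimethyl-2-(prop-2-en-1-yl)hept-5-enoate | CC(C)=CC[C@H](O)[C@@](C(=O)OCC)(C)CC=C | intermediate
8 | (2R,3S)-2,6-dimethyl-2-(prop-2-en-1-yl)hept-5-ene-1,3-diol | CC(C)=CC[C@H](O)[C@](CO)(C)CC=C | intermediate
9 | (2S,3S)-2,6-dimethyl-2-(prop-2-en-1-yl)hept-5-ene-1,3-diol | CC(C)=CC[C@H](O)[C@@](CO)(C)CC=C | intermediate
10 | 2,5-dimethoxytetrahydrofuran (cis/trans mixture) | COC1CCC(OC)O1 | starting material
11 | succinaldehyde (butanedial) | O=CCCC=O | intermediate
12 | 1,1,6,6-tetrabromohexa-1,5-diene | BrC(Br)=CCCC=C(Br)Br | intermediate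
13 | triboryl intermediate from 8: (2R,3S) skeleton of 8 with a 9-borabicyclo[3.3.1]nonan-9-yl group on the terminal carbon of the former allyl group and on both oxygens | CC(C)=CC[C@H](OB1C2CCCC1CCC2)[C@](COB1C2CCCC1CCC2)(C)CCCB1C2CCCC1CCC2 | intermediate
14 | (2R,3S)-2-[(4Z)-4,9,9-tribromonona-4,8-dien-1-yl]-2,6-dimethylhept-5-ene-1,3-diol | CC(C)=CC[C@H](O)[C@](CO)(C)CCC/C(Br)=C/CCC=C(Br)Br | intermediate
15 | triboryl intermediate from 9: (2S,3S) skeleton of 9, borylated as in 13 | CC(C)=CC[C@H](OB1C2CCCC1CCC2)[C@@](COB1C2CCCC1CCC2)(C)CCCB1C2CCCC1CCC2 | intermediate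
16 | (5S,6R,10Z,14Z,19S,20S)-10,15-dibromo-6,19-bis(hydroxymethyl)-2,6,19,23-tetramethyltetracosa-2,10,14,22-tetraene-5,20-diol | CC(C)=CC[C@H](O)[C@](CO)(C)CCC/C(Br)=C/CC/C=C(Br)/CCC[C@@](C)(CO)[C@@H](O)CC=C(C)C | intermediate
17 | (2R,6Z,10Z,15S)-6,11-dibromo-2,15-dimethyl-2,15-bis(4-methylpent-3-enoyl)hexadeca-6,10-dienedial (meso) | CC(C)=CCC(=O)[C@](C=O)(C)CCC/C(Br)=C/CC/C=C(Br)/CCC[C@@](C)(C=O)C(=O)CC=C(C)C | intermediate
18 | CNP0297042.3, 1-[(1R,2R,3Z)-2-hydroxy-3-{4-[(1Z,2R,3S)-2-hydroxy-3-methyl-3-(4-methylpent-3-enoyl)cyclohexylidene]butylidene}-1-methylcyclohexyl]-4-methylpent-3-en-1-one | CC(C)=CCC(=O)[C@]1(C)CCC/C(=C/CC/C=C2/CCC[C@](C)(C(=O)CC=C(C)C)[C@@H]2O)[C@H]1O | target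

## Step count and risks

Total step count: 8. Longest linear sequence: 7 steps (1 → 5 → 6/7 → 8/9 → 14 → 16 → 17 → 18); step 4 is a one-step side branch.

Three steps most likely to fail:

**Step 8.** The ligand must override the bias of the adjacent quaternary centre in one of the two rings. The alkenyl bromides are less reactive than iodides. Because both C–Br bonds point toward the linker, nickel-mediated alkenyl–alkenyl homocoupling to a cyclohexa-1,3-diene is a real competitor, which is why nickel is kept at 2 mol %. The fallback sets out from 17 and comes back at 18, and separates ring closure from carbinol control. Compound 17 is cyclized twice with CrCl2 and catalytic NiCl2 in DMSO without chiral ligand to the ring-closed bis(allylic alcohol) as a mixture of carbinol epimers F1. Dess–Martin periodinane oxidizes both ring hydroxyls to give the meso tetraketone F2. The two ring enone carbonyls are the only conjugated ketones, and they are reduced under catalyst control with Me-CBS oxazaborolidine (the enantiomer chosen on a model ring ketone) and catecholborane at −78 °C, which leaves the saturated side-chain ketones and gives 18.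

**Step 5.** The trans-selective mono-coupling of a symmetric tetrabromide with an alkylborane carrying two O–B groups may give double coupling, loss of HBr to an alkyne, or poor conversion. The fallback sets out from 8 and comes back at 14, and changes the organometallic partner from boron to zinc. Diol 8 is protected (2,2-dimethoxypropane, TsOH) as the acetonide F3, hydroborated with 9-BBN to the alkylborane F4, and iodinated (I2, NaOMe) to the primary iodide F5. Zinc insertion (Zn dust, LiCl, THF) gives the alkylzinc iodide F6. A trans-selective Negishi mono-alkylation of 12 with PdCl2(DPEphos) (DPEphos = bis[2-(diphenylphosphino)phenyl] ether) then gives the coupled acetonide F7, and aqueous AcOH frees 14.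

**Step 2.** The hindered ketone may react slowly, reagent control may be incomplete for one enantiomer of 5, and diols 8 and 9 differ only in the placement of methyl and allyl, so the silica separation in step 3 may be poor. The fallback sets out from 5 and comes back at 17, and resolves before reduction. Racemic 5 is split by preparative chromatography on a chiral stationary phase (supercritical CO2/MeOH) into the (2S)-keto ester F8 and the (2R)-keto ester F9; both are needed, so nothing is discarded. LiAlH4 reduces each to a diol that is a pair of C3 epimers, the (2R)-diol F10 from F8 and the (2S)-diol F11 from F9. Because the C3 carbinols are oxidized later, the epimers converge. F10 is hydroborated to the triboryl intermediate F12 and coupled with 12 as in step 5 to the tribromide diol F13. F11 is hydroborated to the triboryl intermediate F14 and coupled with F13 as in step 6 to the tetraol F15. Dess–Martin oxidation as in step 7 then gives 17.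

## Further compounds

F1 | step 8 | ring-closed bis(allylic alcohol), mixture of carbinol epimers (18 and its epimers at the two CH–OH carbons) | CC(C)=CCC(=O)[C@]1(C)CCC/C(=C/CC/C=C2/CCC[C@](C)(C(=O)CC=C(C)C)C2O)C1O
F2 | step 8 | meso tetraketone, 18 with both ring hydroxyls oxidized to ketones | CC(C)=CCC(=O)[C@]1(C)CCC/C(=C/CC/C=C2/CCC[C@](C)(C(=O)CC=C(C)C)C2=O)C1=O
F3 | step 5 | acetonide (2,2-dimethyl-1,3-dioxane) of 8 | CC(C)=CC[C@@H]1OC(C)(C)OC[C@@]1(C)CC=C
F4 | step 5 | B-alkyl-9-BBN from F3 (boron on the terminal carbon of the former allyl group) | CC(C)=CC[C@@H]1OC(C)(C)OC[C@@]1(C)CCCB1C2CCCC1CCC2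
F5 | step 5 | primary iodide from F4 | CC(C)=CC[C@@H]1OC(C)(C)OC[C@@]1(C)CCCI
F6 | step 5 | alkylzinc iodide from F5 | CC(C)=CC[C@@H]1OC(C)(C)OC[C@@]1(C)CCC[Zn]I
F7 | step 5 | acetonide of 14 | CC(C)=CC[C@@H]1OC(C)(C)OC[C@@]1(C)CCC/C(Br)=C/CCC=C(Br)Br
F8 | step 2 | ethyl (2S)-2,6-dimethyl-3-oxo-2-(prop-2-en-1-yl)hept-5-enoate | CC(C)=CCC(=O)[C@](C(=O)OCC)(C)CC=C
F9 | step 2 | ethyl (2R)-2,6-dimethyl-3-oxo-2-(prop-2-en-1-yl)hept-5-enoate | CC(C)=CCC(=O)[C@@](C(=O)OCC)(C)CC=C
F10 | step 2 | (2R)-2,6-dimethyl-2-(prop-2-en-1-yl)hept-5-ene-1,3-diol, both C3 epimers | CC(C)=CCC(O)[C@](CO)(C)CC=C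
F11 | step 2 | (2S)-2,6-dimethyl-2-(prop-2-en-1-yl)hept-5-ene-1,3-diol, both C3 epimers | CC(C)=CCC(O)[C@@](CO)(C)CC=C
F12 | step 2 | triboryl intermediate from F10, borylated as in 13 | CC(C)=CCC(OB1C2CCCC1CCC2)[C@](COB1C2CCCC1CCC2)(C)CCCB1C2CCCC1CCC2
F13 | step 2 | (2R)-2-[(4Z)-4,9,9-tribromonona-4,8-dien-1-yl]-2,6-dimethylhept-5-ene-1,3-diol, both C3 epimers | CC(C)=CCC(O)[C@](CO)(C)CCC/C(Br)=C/CCC=C(Br)Br
F14 | step 2 | triboryl intermediate from F11, borylated as in 15 | CC(C)=CCC(OB1C2CCCC1CCC2)[C@@](COB1C2CCCC1CCC2)(C)CCCB1C2CCCC1CCC2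
F15 | step 2 | (6R,10Z,14Z,19S)-10,15-dibromo-6,19-bis(hydroxymethyl)-2,6,19,23-tetramethyltetracosa-2,10,14,22-tetraene-5,20-diol, carbinol epimers at C5 and C20 | CC(C)=CCC(O)[C@](CO)(C)CCC/C(Br)=C/CC/C=C(Br)/CCC[C@@](C)(CO)C(O)CC=C(C)C
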